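All constants are invented; the flask was simulated.

all flasks: time 50 min

| charge | substrate | reagent | remark |
|---|---|---|---|
| alpha | 0.020 M | 1.05 equiv | everything together at the start |
| epsilon | 0.020 M | 1.05 equiv (fed, over 40 min) | all else is in the flask from the start; the feed brings no volume worth counting |
| gamma | 0.020 M (fed, over 40 min) | 1.05 equiv | all else is in the flask from the start; the feed brings no volume worth counting |

    substrate + reagent ⇌ intermediate A (K1 = 1800 M⁻¹, k1 = 0.0229 M⁻¹ s⁻¹)
    intermediate A → intermediate C (k2 = 0.00195 s⁻¹)
    intermediate C → intermediate D (k3 = 7.82 × 10⁻⁴ s⁻¹)
    2 substrate → homo dimer (k4 = 0.0560 M⁻¹ s⁻¹)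
    substrate ⇌ dormant form (K5 = 1.91, k5 = 0.0150 s⁻¹)
    intermediate A ⇌ intermediate B (K6 = 12, k6 = 6.16 × 10⁻⁴ s⁻¹)
    reagent + intermediate D → product (k7 = 0.0204 M⁻¹ s⁻¹)

- which flask leads in amount of homo dimer, in percent of the substrate charged ("all alike" within 1.5 percentage points) (alpha / epsilon / gamma / all alike)
- how much homo dimer is there at the end, in percent of the substrate charged: alpha
- how much homo dimer is there at the end, in percent of the substrate charged: epsilon
- how much homo dimer is there at the end, in percent of the substrate charged: gamma

- percent here means substrate units held: one homo dimer counts as two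
- for a step with 2 of a species take k times the square, and two of it per event
- run time (alpha): 50 min

The exchange of substrate with dormant form is the easy step: it relaxes with a half-life of 0.506 min, quicker than capture by reagent at 24 min in alpha, so we treat both as one pool, of which a share 0.344 is free substrate. Free substrate leaves in two ways: dimerising, at twice 0.0560 M⁻¹ s⁻¹ times c(substrate) squared, and capture, at 0.0229 M⁻¹ s⁻¹ times c(substrate) times c(reagent). Capture's way back, at 1.27 × 10⁻⁵ s⁻¹, is small beside the onward 0.00195 s⁻¹, so we drop it. The two losses are equal where c(substrate)/c(reagent) equals the capture constant over twice the dimer constant, 0.204: this crossing ratio is a selectivity factor. Above it, dimer takes the larger part of the substrate lost.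

Relaxed alpha starts at 0.327, which is 1.60 times the crossing ratio. With reagent held at its charge, capture is pseudo-first-order on the pool at 0.00992 min⁻¹. Solving alpha to 50 min with 0.609 as the first-order survival, we reckon 37.5% in the pool, 30.4% captured and 32.2% as dimer.

Gamma's ratio, with nothing lost, reaches the crossing 25.0 min into the feed. Correcting the growing pool for capture gives 14.9% dimer by the end of the feed, with 67.7% pooled, and 7.27% more afterwards, so 22.1%.

The weak link is the relaxed start: alpha and epsilon begin with substrate wholly free. Integrating that excess over the relaxation gives a burst of 6.53% dimer. Restarting from the smaller pool puts alpha at 35.3%. Epsilon, with reagent counted as fed and none of it consumed, has on average 60.0% of the reagent charge over the run, which gives 39.1%, so we put epsilon first.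

The forecast, noting for epsilon that “reagent builds slowly”, gave 35% for alpha, 41.5% for epsilon and 21% for gamma, with epsilon leading.

The simulation gives 34.6% for alpha, 40.9% for epsilon and 20.3% for gamma, so epsilon leads, beside our 35.3%, 39.1% and 22.1%. In alpha, c(substrate)/c(reagent) reads 0.219 at 25.0 min and 0.177 at 50.0 min, on either side of 0.204. The neighbour of gamma charged with 4.20 equiv of reagent has a reckoned ratio of 0.0818 with the whole charge pooled and reagent as charged, below the crossing, and at that ratio dimer takes 28.6% of the loss. That neighbour ends with 9.32% homo dimer, which is 13.7% of what left its pool, against 20.3% homo dimer in gamma.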